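The numbers in the tables stem from a simulated flask for an exercise; noise was put on by code.

- Q is what this flask is wanted for, yet it comes and goes: in the birch run it falls from 34.6% at 6.00 min to 4.4% at 25.0 min while G stays at or below 0.6%, so I keep a ledger of the L charged, with each mole entered as L, as Q, or as lost Q.

| flask | L | E | remark | time |
|---|---|---|---|---|
| birch | 0.10 M | 0.74 equiv | run made earlier |  |
| maple | 0.10 M | 1.7 equiv | run made earlier |  |
| alder | 0.050 M | 1.1 equiv | run made earlier |  |
| flask | 0.10 M | 1.10 equiv |  | 2.0 h |

- birch (time / min: Q / %, G / %): 1.33: 29.8, 0.6; 6.00: 34.6, 0; 25.0: 4.4, 0.5; 120: 0.6, 0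
- maple (time / min: Q / %, G / %): 1.33: 54.1, 0.1; 6.00: 44.1, 2.3; 25.0: 3.8, 1.4; 120: 0, 0.7
- alder (time / min: Q / %, G / %): 1.33: 26.8, 0.4; 6.00: 39.1, 0.3; 25.0: 8.4, 0; 120: 0.4, 0

(readings scatter by 0.5 percentage points)



- the best time, 2.0 h at the latest, for Q
- the amount of Q, in percent of the L charged, at that time

- Birch has the least E, so I read its fall as a first-order loss of 0.109 min⁻¹.
- Maple has the L charge of this flask and 54.1% Q after 1.33 min, and the second-order law for L with E turns that into a making constant of 0.425 min⁻¹ at this charge.
- Their quotient 3.92 is my head start, the making constant at the L charge over the loss constant, a selectivity factor for this charge; Q peaks where making equals loss, which reads q = S·l·e, with q, l and e the amounts of Q, L and E as fractions of the L charged.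
- For the flask I open the entry with 33.3% of L left, where each L gone has taken one E, so e is 0.433, and the second-order law puts that at 3.93 min.
- Q rises steeply, so I set its mean up to then at 0.667 of its top, and the ledger balances with 51.9% Q and 14.8% lost.
- The peak rule there asks for 56.6%, above the ledger's entry, so by my reckoning making is still slightly ahead, and I commit to about the ledger's 51.9% of Q at 0.0655 h; by 2.0 h my loss constant has run 13.1 lifetimes, which moves the Q entry into lost.
- The forecast gives 45% at 0.055 h, lower and earlier than my entry, holding that “the loss accelerates”.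
- The flask gives 49.5% at 0.0519 h, so my entry stands 2.4 percentage points high and 0.0136 h late.

    Q → X (k = 0.00210 s⁻¹)
    Q + E → D + Z (k = 0.00830 L mol⁻¹ s⁻¹)
    Z + E → D + G (k = 0.0430 L mol⁻¹ s⁻¹)
    L + E → D + Q (k = 0.0970 L mol⁻¹ s⁻¹)
    G → J (k = 0.00570 s⁻¹)

- At 0.0238 h the flask makes Q 2.72 times faster than it uses it up, each step taken net, and Q → X then takes 4.2 times as much Q as Q + E does, while at the best time the amounts in the flask put q/(l·e) at 4.01, beside my head start of 3.92. In the neighbouring flask, with 0.040 M of L at the same equivalents, I reckon the head start down in proportion to the L charge, to 1.57, and the highest Q of that neighbouring flask is 37.6%.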